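The route rests on disconnecting the aryl ether bond O1–C8a of ring C. Since O1 is the oxygen of the benzylic C2 carbinol and C8a is a ring A carbon, all stereochemistry can be built on an open-chain 1,3-diarylpropane-1,2,3-triol: bromine on ring A marks C8a (which locks prenyl at C6), the C2 hydroxyl alone is free, O3 carries TBS and O4 the more labile TES. A single palladium-catalysed intramolecular C–O coupling then closes ring C without touching C2, so the anti C2/C3 relation becomes the 2,3-trans ring. Giving O3 and O4 different silyl groups lets C4 be oxidised later as a mono-alcohol, not as a vicinal diol.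

Key step: step 12

Assumption: [(tert-butyldimethylsilyl)oxy]acetic acid, (S)-4-benzyloxazolidin-2-one and LiN(iPr)2 solution are taken as purchasable.
Notation: flavonoid numbering (O1, C2, C3, C4, C4a, C5–C8, C8a, ring B primed) is used for the open-chain intermediates as well. MOM = methoxymethyl, TBS = tert-butyldimethylsilyl, TES = triethylsilyl, prenyl = 3-methylbut-2-en-1-yl, geranyl = (2E)-3,7-dimethylocta-2,6-dien-1-yl.

Step 1
Reactants: 1 5-bromoresorcinol
Product: 2 1-bromo-3,5-bis(methoxymethoxy)benzene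
Conditions: MOMCl, iPr2NEt, CH2Cl2, 0 °C → rt
Reagents that add atoms: chloromethyl methyl ether (MOMCl), COCCl
Why: O-alkylation of both phenols by the α-chloro ether (Williamson-type MOM protection) should be complete because nothing else in 1 is nucleophilic and the aryl bromide is inert.

Step 2
Reactants: 2 1-bromo-3,5-bis(methoxymethoxy)benzene; 3 prenyl bromide (1-bromo-3-methylbut-2-ene)
Product: 5 5-bromo-1,3-bis(methoxymethoxy)-2-(3-methylbut-2-en-1-yl)benzene, via 4-bromo-2,6-bis(methoxymethoxy)phenyllithium 4 (not isolated)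
Conditions: LiN(iPr)2, THF, −78 °C; then CuBr·SMe2 (10 mol%), 3, −78 → 0 °C
Reagents that add atoms: none
Why: Directed ortho-metalation with a lithium amide (which cannot undergo halogen–lithium exchange) should remove the proton flanked by both OMOM groups, the most activated ring position and para to bromine so that no aryne can form, and copper-catalysed SN2 allylation of the aryllithium with the primary allylic bromide then places prenyl at the future C6.

Step 3
Reactants: 5 5-bromo-1,3-bis(methoxymethoxy)-2-(3-methylbut-2-en-1-yl)benzene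
Product: 7 6-bromo-2,4-bis(methoxymethoxy)-3-(3-methylbut-2-en-1-yl)benzaldehyde, via 6-bromo-2,4-bis(methoxymethoxy)-3-prenylphenyllithium 6 (not isolated)
Conditions: LiN(iPr)2, THF, −78 °C; DMF, −78 °C; AcOH quench at −78 °C
Reagents that add atoms: N,N-dimethylformamide (DMF), CN(C)C=O
Why: A second directed ortho-metalation at the only remaining kind of ring proton, acidified by the flanking OMOM group and bromine, followed by formylation with DMF should give the aldehyde, since the ortho-bromoaryllithium does not lose LiBr at −78 °C and the cold acidic quench releases the formyl group.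

Step 4
Reactants: 8 resorcinol
Product: 9 1,3-bis(methoxymethoxy)benzene
Conditions: MOMCl, iPr2NEt, CH2Cl2, 0 °C → rt
Reagents that add atoms: chloromethyl methyl ether (MOMCl), COCCl
Why: The same Williamson-type MOM protection as in step 1 converts both phenols into the acetal ethers that later direct lithiation.

Step 5
Reactants: 9 1,3-bis(methoxymethoxy)benzene; 10 geranyl bromide
Product: 12 2-[(2E)-3,7-dimethylocta-2,6-dien-1-yl]-1,3-bis(methoxymethoxy)benzene, via 2,6-bis(methoxymethoxy)phenyllithium 11 (not isolated)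
Conditions: n-BuLi, THF, 0 °C; then CuBr·SMe2 (10 mol%), 10, −78 °C → rt
Reagents that add atoms: none
Why: Directed ortho-metalation by n-BuLi occurs at C2 between the two OMOM groups, and copper-catalysed SN2 coupling of the aryllithium at the primary allylic carbon of geranyl bromide keeps the E alkene intact.

Step 6
Reactants: 13 (S)-4-benzyloxazolidin-2-one; 14 [(tert-butyldimethylsilyl)oxy]acetic acid
Product: 16 (4S)-4-benzyl-3-{[(tert-butyldimethylsilyl)oxy]acetyl}oxazolidin-2-one, via silyloxyacetic pivalic mixed anhydride 15 (not isolated)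
Conditions: t-BuCOCl, Et3N, THF, −20 °C; then LiCl, 13, −20 °C → rt
Reagents that add atoms: none
Why: N-acylation of the oxazolidinone through a mixed anhydride (LiCl/Et3N activation) should be regioselective because the hindered pivaloyl carbonyl steers attack to the glycolyl carbonyl, and the auxiliary stereocentre is untouched.

Step 7
Reactants: 16 (4S)-4-benzyl-3-{[(tert-butyldimethylsilyl)oxy]acetyl}oxazolidin-2-one; 7 6-bromo-2,4-bis(methoxymethoxy)-3-(3-methylbut-2-en-1-yl)benzaldehyde
Product: 18 (4S)-4-benzyl-3-[(2S,3R)-3-[6-bromo-2,4-bis(methoxymethoxy)-3-(3-methylbut-2-en-1-yl)phenyl]-2-[(tert-butyldimethylsilyl)oxy]-3-hydroxypropanoyl]oxazolidin-2-one, via Z-dibutylboron enolate of imide 16 17 (not isolated)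
Conditions: Bu2BOTf, Et3N, CH2Cl2, −78 → 0 °C; then 7, −78 → 0 °C; pH 7 buffer, MeOH, H2O2, 0 °C
Reagents that add atoms: none
Why: Evans syn-aldol reaction, in which the Z boron enolate reacts through a chair Zimmerman–Traxler transition state on the enolate face opposite the benzyl group of the (S)-auxiliary, which should set the silyloxy carbon (future C3) as S and the carbinol carbon (future C4) as R in a syn relation.

Step 8
Reactants: 18 syn-aldol adduct
Product: 19 (4S)-4-benzyl-3-[(2S,3R)-3-[6-bromo-2,4-bis(methoxymethoxy)-3-(3-methylbut-2-en-1-yl)phenyl]-2-[(tert-butyldimethylsilyl)oxy]-3-[(triethylsilyl)oxy]propanoyl]oxazolidin-2-one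
Conditions: TESOTf, 2,6-lutidine, CH2Cl2, −78 °C
Reagents that add atoms: triethylsilyl trifluoromethanesulfonate (TESOTf), CC[Si](CC)(CC)OS(=O)(=O)C(F)(F)F
Why: Silylation of the hindered benzylic alcohol with a silyl triflate and a hindered pyridine base is fast at −78 °C, where retro-aldol cleavage and attack on the aryl MOM ethers should not compete, and TES is chosen so that O4 can later be freed beside the TBS ether on O3.

Step 9
Reactants: 19 bis-silylated imide
Product: 20 (2R,3R)-3-[6-bromo-2,4-bis(methoxymethoxy)-3-(3-methylbut-2-en-1-yl)phenyl]-2-[(tert-butyldimethylsilyl)oxy]-3-[(triethylsilyl)oxy]propan-1-ol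
Conditions: LiBH4, THF, 0 °C → rt
Reagents that add atoms: none
Why: Reductive cleavage of the N-acyl oxazolidinone by borohydride attack at the exocyclic carbonyl gives the primary alcohol and returns the auxiliary, while the aryl bromide, acetals, alkene and silyl ethers are inert to LiBH4.

Step 10
Reactants: 20 primary alcohol
Product: 21 (2S,3R)-3-[6-bromo-2,4-bis(methoxymethoxy)-3-(3-methylbut-2-en-1-yl)phenyl]-2-[(tert-butyldimethylsilyl)oxy]-3-[(triethylsilyl)oxy]propanal
Conditions: Dess–Martin periodinane, pyridine, CH2Cl2, 0 °C → rt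
Reagents that add atoms: none
Why: Dess–Martin oxidation under pyridine buffering converts the primary alcohol into the aldehyde under neutral conditions that should not epimerise the α-silyloxy stereocentre or cleave the silyl and MOM ethers.

Step 11
Reactants: 12 2-geranyl-1,3-bis(methoxymethoxy)benzene; 21 α,β-bis(silyloxy) aldehyde
Product: 23 (1R,2R,3R)-3-[6-bromo-2,4-bis(methoxymethoxy)-3-(3-methylbut-2-en-1-yl)phenyl]-2-[(tert-butyldimethylsilyl)oxy]-1-{3-[(2E)-3,7-dimethylocta-2,6-dien-1-yl]-2,4-bis(methoxymethoxy)phenyl}-3-[(triethylsilyl)oxy]propan-1-ol, via 3-geranyl-2,4-bis(methoxymethoxy)phenyllithium 22 (not isolated)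
Conditions: 12 (slight excess over base), n-BuLi, TMEDA, Et2O, 0 °C; then 21, −78 °C; AcOH/THF quench at −78 °C
Reagents that add atoms: none
Why: Directed ortho-metalation of 12 next to an OMOM group gives the ring B aryllithium, whose 1,2-addition to the aldehyde follows the polar Felkin–Anh model (the non-chelating TBS ether antiperiplanar to the incoming aryl), which should set the new carbinol (future C2) as R, anti to O3, and at −78 °C carbonyl addition should outrun bromine–lithium exchange on ring A.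

Step 12
Reactants: 23 open-chain triol derivative with free C2 hydroxyl, O3-TBS, O4-TES and bromine at C8a
Product: 24 (2R,3R,4R)-3-[(tert-butyldimethylsilyl)oxy]-2-{3-[(2E)-3,7-dimethylocta-2,6-dien-1-yl]-2,4-bis(methoxymethoxy)phenyl}-5,7-bis(methoxymethoxy)-6-(3-methylbut-2-en-1-yl)-4-[(triethylsilyl)oxy]chromane (2,3-trans, 3,4-trans)
Conditions: Pd(OAc)2 (5 mol%), 2-(di-tert-butylphosphino)-1,1′-binaphthyl (6 mol%), Cs2CO3, toluene, 80 °C
Reagents that add atoms: none
Why: Zerovalent palladium, formed in the flask from Pd(OAc)2 and the bulky di-tert-butyl(binaphthyl)phosphine, adds oxidatively into the C8a–Br bond, Cs2CO3 deprotonates the palladium-bound C2 hydroxyl, and C–O reductive elimination from the resulting seven-membered oxapalladacycle forms O1–C8a. The closest known reaction type is the palladium-catalysed intramolecular etherification of aryl bromides with secondary alcohols that gives chromans (a Buchwald–Hartwig-type C–O coupling), applied here to a more heavily substituted substrate. Ring C, the six-membered ring O1–C2–C3–C4–C4a–C8a, closes by substitution at the arene carbon C8a by the oxygen of a side chain that is anchored at the neighbouring C4a. No stereocentre is created: the C2–O bond is never broken, so C2 stays R, the anti C2/C3 relation from step 11 becomes the 2,3-trans ring relation, and C3 and C4 are spectators. The step needs reductive elimination to beat β-hydride loss from the benzylic alkoxide, which the bulky electron-rich ligand secures, and it needs O2 to be the only oxygen that can couple, which is secured because O3 and O4 are silylated and O3 carries the bulkier TBS group that resists a 1,2-shift to the C2 alkoxide under carbonate in toluene. The position of bromine, meta to both OMOM groups and next to the C4 side chain, fixes prenyl at C6 and not at C8.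

Step 13
Reactants: 24 flavan 3-O-TBS 4-O-TES ether
Product: 25 (2R,3S,4R)-3-[(tert-butyldimethylsilyl)oxy]-2-{3-[(2E)-3,7-dimethylocta-2,6-dien-1-yl]-2,4-bis(methoxymethoxy)phenyl}-5,7-bis(methoxymethoxy)-6-(3-methylbut-2-en-1-yl)chroman-4-ol
Conditions: HF·pyridine, pyridine, THF, 0 °C
Reagents that add atoms: none
Why: Fluoride-mediated desilylation with buffered HF·pyridine should cleave the more labile TES ether selectively beside the secondary TBS ether and the aryl MOM ethers, and the buffered medium avoids ionisation of the electron-rich benzylic C4–O bond.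

Step 14
Reactants: 25 flavan-4-ol
Product: 26 (2R,3R)-3-[(tert-butyldimethylsilyl)oxy]-2-{3-[(2E)-3,7-dimethylocta-2,6-dien-1-yl]-2,4-bis(methoxymethoxy)phenyl}-5,7-bis(methoxymethoxy)-6-(3-methylbut-2-en-1-yl)chroman-4-one
Conditions: Dess–Martin periodinane, pyridine, CH2Cl2, 0 °C → rt
Reagents that add atoms: none
Why: Dess–Martin oxidation of the single free secondary benzylic alcohol gives the C4 ketone, and because O3 is still silylated there is no vicinal diol to cleave and the neutral conditions should neither epimerise C3 nor open ring C.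

Step 15
Reactants: 26 protected flavanonol
Product: 27 (2R,3R)-2-{3-[(2E)-3,7-dimethylocta-2,6-dien-1-yl]-2,4-dihydroxyphenyl}-3,5,7-trihydroxy-6-(3-methylbut-2-en-1-yl)chroman-4-one (CNP0166115.1)
Conditions: HCl (1 M in MeOH), 35 °C
Reagents that add atoms: none
Why: Acid-catalysed acetal exchange with methanol removes the four aryl MOM ethers and the same medium solvolyses the secondary TBS ether, while the dilute acid and low temperature should keep the prenyl and geranyl chains from cyclising onto the freed ortho phenols and leave the trans 2R,3R centres unchanged.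

Compound list
1 | 5-bromoresorcinol | Oc1cc(O)cc(Br)c1 | starting material
2 | 1-bromo-3,5-bis(methoxymethoxy)benzene | COCOc1cc(Br)cc(OCOC)c1 | intermediate
3 | prenyl bromide | CC(C)=CCBr | starting material
4 | 4-bromo-2,6-bis(methoxymethoxy)phenyllithium | [Li]c1c(OCOC)cc(Br)cc1OCOC | intermediate (not isolated)
5 | 5-bromo-1,3-bis(methoxymethoxy)-2-(3-methylbut-2-en-1-yl)benzene | CC(C)=CCc1c(OCOC)cc(Br)cc1OCOC | intermediate
6 | 6-bromo-2,4-bis(methoxymethoxy)-3-prenylphenyllithium | [Li]c1c(Br)cc(OCOC)c(CC=C(C)C)c1OCOC | intermediate (not isolated)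
7 | 6-bromo-2,4-bis(methoxymethoxy)-3-(3-methylbut-2-en-1-yl)benzaldehyde | O=Cc1c(Br)cc(OCOC)c(CC=C(C)C)c1OCOC | intermediate
8 | resorcinol | Oc1cccc(O)c1 | starting material
9 | 1,3-bis(methoxymethoxy)benzene | COCOc1cccc(OCOC)c1 | intermediate
10 | geranyl bromide | CC(C)=CCC/C(C)=C/CBr | starting material
11 | 2,6-bis(methoxymethoxy)phenyllithium | [Li]c1c(OCOC)cccc1OCOC | intermediate (not isolated)
12 | 2-[(2E)-3,7-dimethylocta-2,6-dien-1-yl]-1,3-bis(methoxymethoxy)benzene | CC(C)=CCC/C(C)=C/Cc1c(OCOC)cccc1OCOC | intermediate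
13 | (S)-4-benzyloxazolidin-2-one | O=C1N[C@@H](Cc2ccccc2)CO1 | starting material
14 | [(tert-butyldimethylsilyl)oxy]acetic acid | CC(C)(C)[Si](C)(C)OCC(=O)O | starting material
15 | [(tert-butyldimethylsilyl)oxy]acetic pivalic anhydride | CC(C)(C)[Si](C)(C)OCC(=O)OC(=O)C(C)(C)C | intermediate (not isolated)
16 | (4S)-4-benzyl-3-{[(tert-butyldimethylsilyl)oxy]acetyl}oxazolidin-2-one | CC(C)(C)[Si](C)(C)OCC(=O)N1[C@@H](Cc2ccccc2)COC1=O | intermediate
17 | Z-dibutylboron enolate of 16 | CCCCB(CCCC)O/C(=C\O[Si](C)(C)C(C)(C)C)N1[C@@H](Cc2ccccc2)COC1=O | intermediate (not isolated)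
18 | (4S)-4-benzyl-3-[(2S,3R)-3-[6-bromo-2,4-bis(methoxymethoxy)-3-(3-methylbut-2-en-1-yl)phenyl]-2-[(tert-butyldimethylsilyl)oxy]-3-hydroxypropanoyl]oxazolidin-2-one | O=C(N1[C@@H](Cc2ccccc2)COC1=O)[C@@H](O[Si](C)(C)C(C)(C)C)[C@H](O)c1c(Br)cc(OCOC)c(CC=C(C)C)c1OCOC | intermediate
19 | (4S)-4-benzyl-3-[(2S,3R)-3-[6-bromo-2,4-bis(methoxymethoxy)-3-(3-methylbut-2-en-1-yl)phenyl]-2-[(tert-butyldimethylsilyl)oxy]-3-[(triethylsilyl)oxy]propanoyl]oxazolidin-2-one | O=C(N1[C@@H](Cc2ccccc2)COC1=O)[C@@H](O[Si](C)(C)C(C)(C)C)[C@H](O[Si](CC)(CC)CC)c1c(Br)cc(OCOC)c(CC=C(C)C)c1OCOC | intermediate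
20 | (2R,3R)-3-[6-bromo-2,4-bis(methoxymethoxy)-3-(3-methylbut-2-en-1-yl)phenyl]-2-[(tert-butyldimethylsilyl)oxy]-3-[(triethylsilyl)oxy]propan-1-ol | OC[C@@H](O[Si](C)(C)C(C)(C)C)[C@H](O[Si](CC)(CC)CC)c1c(Br)cc(OCOC)c(CC=C(C)C)c1OCOC | intermediate
21 | (2S,3R)-3-[6-bromo-2,4-bis(methoxymethoxy)-3-(3-methylbut-2-en-1-yl)phenyl]-2-[(tert-butyldimethylsilyl)oxy]-3-[(triethylsilyl)oxy]propanal | O=C[C@@H](O[Si](C)(C)C(C)(C)C)[C@H](O[Si](CC)(CC)CC)c1c(Br)cc(OCOC)c(CC=C(C)C)c1OCOC | intermediate
22 | 3-geranyl-2,4-bis(methoxymethoxy)phenyllithium | CC(C)=CCC/C(C)=C/Cc1c(OCOC)ccc([Li])c1OCOC | intermediate (not isolated)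
23 | (1R,2R,3R)-3-[6-bromo-2,4-bis(methoxymethoxy)-3-(3-methylbut-2-en-1-yl)phenyl]-2-[(tert-butyldimethylsilyl)oxy]-1-{3-[(2E)-3,7-dimethylocta-2,6-dien-1-yl]-2,4-bis(methoxymethoxy)phenyl}-3-[(triethylsilyl)oxy]propan-1-ol (key-step precursor) | CC(C)=CCC/C(C)=C/Cc1c(OCOC)ccc([C@@H](O)[C@@H](O[Si](C)(C)C(C)(C)C)[C@H](O[Si](CC)(CC)CC)c2c(Br)cc(OCOC)c(CC=C(C)C)c2OCOC)c1OCOC | intermediate
24 | (2R,3R,4R)-3-[(tert-butyldimethylsilyl)oxy]-2-{3-[(2E)-3,7-dimethylocta-2,6-dien-1-yl]-2,4-bis(methoxymethoxy)phenyl}-5,7-bis(methoxymethoxy)-6-(3-methylbut-2-en-1-yl)-4-[(triethylsilyl)oxy]chromane (key-step product) | CC(C)=CCC/C(C)=C/Cc1c(OCOC)ccc([C@H]2Oc3cc(OCOC)c(CC=C(C)C)c(OCOC)c3[C@@H](O[Si](CC)(CC)CC)[C@@H]2O[Si](C)(C)C(C)(C)C)c1OCOC | intermediate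
25 | (2R,3S,4R)-3-[(tert-butyldimethylsilyl)oxy]-2-{3-[(2E)-3,7-dimethylocta-2,6-dien-1-yl]-2,4-bis(methoxymethoxy)phenyl}-5,7-bis(methoxymethoxy)-6-(3-methylbut-2-en-1-yl)chroman-4-ol | CC(C)=CCC/C(C)=C/Cc1c(OCOC)ccc([C@H]2Oc3cc(OCOC)c(CC=C(C)C)c(OCOC)c3[C@@H](O)[C@@H]2O[Si](C)(C)C(C)(C)C)c1OCOC | intermediate
26 | (2R,3R)-3-[(tert-butyldimethylsilyl)oxy]-2-{3-[(2E)-3,7-dimethylocta-2,6-dien-1-yl]-2,4-bis(methoxymethoxy)phenyl}-5,7-bis(methoxymethoxy)-6-(3-methylbut-2-en-1-yl)chroman-4-one | CC(C)=CCC/C(C)=C/Cc1c(OCOC)ccc([C@H]2Oc3cc(OCOC)c(CC=C(C)C)c(OCOC)c3C(=O)[C@@H]2O[Si](C)(C)C(C)(C)C)c1OCOC | intermediate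
27 | (2R,3R)-2-{3-[(2E)-3,7-dimethylocta-2,6-dien-1-yl]-2,4-dihydroxyphenyl}-3,5,7-trihydroxy-6-(3-methylbut-2-en-1-yl)chroman-4-one | CC(C)=CCC/C(C)=C/Cc1c(O)ccc([C@H]2Oc3cc(O)c(CC=C(C)C)c(O)c3C(=O)[C@@H]2O)c1O | target

Total step count: 15.
Longest linear sequence: 12 steps (steps 1, 2, 3, 7, 8, 9, 10, 11, 12, 13, 14, 15, from 5-bromoresorcinol).

Steps most likely to fail

Step 12. What may go wrong: β-hydride elimination from the palladium alkoxide (oxidation at C2 with loss of bromine), stalling of reductive elimination in the crowded substrate, or a carbonate-induced 1,2-shift of TBS from O3 to O2 followed by five-membered closure through O3. The fallback sets out from 23 and returns at 24. It closes the other ether bond, O1–C2, by a Mitsunobu reaction, which inverts C2 and therefore needs the C2 epimer. Dess–Martin oxidation of 23 would give the aryl ketone (2S,3R)-1-(ring B aryl)-3-(ring A bromoaryl)-2-(TBS-oxy)-3-(TES-oxy)propan-1-one F1. Reduction with LiBH(s-Bu)3 in THF at −78 °C under Felkin–Anh control (hydride anti to the C3 silyloxy group, which with hydride as the incoming group gives the syn carbinol) would give the (1S,2R,3R) carbinol F2. Miyaura borylation (Pd(dppf)Cl2, B2pin2, KOAc, dioxane, 90 °C, where acetate is too weak a base for C–O coupling) would give the C8a pinacol boronate F3. Oxidation with NaBO3·4H2O in THF/H2O would give the C8a phenol F4. Mitsunobu cyclisation (PPh3, DIAD, THF, 0 °C) then closes ring C with inversion at C2 to give 24.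

Step 11. What may go wrong: insufficient facial selectivity in the addition to the α,β-bis(silyloxy) aldehyde, deprotonation of the benzylic–allylic CH2 of 12 in competition with ring lithiation, or bromine–lithium exchange on ring A. The fallback sets out from 21 and returns at 24. It uses both C2 epimers instead of one: the addition is run as in step 11 and the epimers are separated. Compound 23 goes through step 12, which retains C2. The syn epimer is the (1S,2R,3R) carbinol F2 of the preceding fallback and goes through the pinacol boronate F3 and the C8a phenol F4 to the Mitsunobu closure, which inverts C2. Both lines therefore converge on 24, and this fallback makes no compound beyond F2 to F4 (entry F0).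

Step 3. What may go wrong: loss of LiBr from the ortho-bromoaryllithium (aryne formation), deprotonation of the benzylic–allylic CH2 of the prenyl group in place of the ring proton, or migration of bromine. The fallback sets out from 5 and returns at 7. It moves the formylation to the free resorcinol, where no organolithium is needed. Brief acid methanolysis of 5 (cat. HCl, MeOH, rt) would give 5-bromo-2-prenylresorcinol F5. Magnesium-mediated ortho-formylation (MgCl2, Et3N, (CH2O)n, MeCN, reflux), which can only occur at the two equivalent positions ortho to a hydroxyl and next to bromine, would give 6-bromo-2,4-dihydroxy-3-prenylbenzaldehyde F6. Protection with MOMCl and iPr2NEt in CH2Cl2 then returns 7.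

Further compounds
F1 | step 12 | (2S,3R)-3-[6-bromo-2,4-bis(methoxymethoxy)-3-(3-methylbut-2-en-1-yl)phenyl]-2-[(tert-butyldimethylsilyl)oxy]-1-{3-[(2E)-3,7-dimethylocta-2,6-dien-1-yl]-2,4-bis(methoxymethoxy)phenyl}-3-[(triethylsilyl)oxy]propan-1-one | CC(C)=CCC/C(C)=C/Cc1c(OCOC)ccc(C(=O)[C@@H](O[Si](C)(C)C(C)(C)C)[C@H](O[Si](CC)(CC)CC)c2c(Br)cc(OCOC)c(CC=C(C)C)c2OCOC)c1OCOC
F2 | step 12 | (1S,2R,3R)-3-[6-bromo-2,4-bis(methoxymethoxy)-3-(3-methylbut-2-en-1-yl)phenyl]-2-[(tert-butyldimethylsilyl)oxy]-1-{3-[(2E)-3,7-dimethylocta-2,6-dien-1-yl]-2,4-bis(methoxymethoxy)phenyl}-3-[(triethylsilyl)oxy]propan-1-ol (C2 epimer of 23) | CC(C)=CCC/C(C)=C/Cc1c(OCOC)ccc([C@H](O)[C@@H](O[Si](C)(C)C(C)(C)C)[C@H](O[Si](CC)(CC)CC)c2c(Br)cc(OCOC)c(CC=C(C)C)c2OCOC)c1OCOC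
F3 | step 12 | (1S,2R,3R)-2-[(tert-butyldimethylsilyl)oxy]-1-{3-[(2E)-3,7-dimethylocta-2,6-dien-1-yl]-2,4-bis(methoxymethoxy)phenyl}-3-[2,4-bis(methoxymethoxy)-3-(3-methylbut-2-en-1-yl)-6-(4,4,5,5-tetramethyl-1,3,2-dioxaborolan-2-yl)phenyl]-3-[(triethylsilyl)oxy]propan-1-ol | CC(C)=CCC/C(C)=C/Cc1c(OCOC)ccc([C@H](O)[C@@H](O[Si](C)(C)C(C)(C)C)[C@H](O[Si](CC)(CC)CC)c2c(B3OC(C)(C)C(C)(C)O3)cc(OCOC)c(CC=C(C)C)c2OCOC)c1OCOC
F4 | step 12 | (1S,2R,3R)-2-[(tert-butyldimethylsilyl)oxy]-1-{3-[(2E)-3,7-dimethylocta-2,6-dien-1-yl]-2,4-bis(methoxymethoxy)phenyl}-3-[6-hydroxy-2,4-bis(methoxymethoxy)-3-(3-methylbut-2-en-1-yl)phenyl]-3-[(triethylsilyl)oxy]propan-1-ol | CC(C)=CCC/C(C)=C/Cc1c(OCOC)ccc([C@H](O)[C@@H](O[Si](C)(C)C(C)(C)C)[C@H](O[Si](CC)(CC)CC)c2c(O)cc(OCOC)c(CC=C(C)C)c2OCOC)c1OCOC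
F0 | step 11 | none | none
F5 | step 3 | 5-bromo-2-(3-methylbut-2-en-1-yl)benzene-1,3-diol | CC(C)=CCc1c(O)cc(Br)cc1O
F6 | step 3 | 6-bromo-2,4-dihydroxy-3-(3-methylbut-2-en-1-yl)benzaldehyde | O=Cc1c(Br)cc(O)c(CC=C(C)C)c1O
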